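Ring A is built de novo instead of being substituted: a Danheiser benzannulation forms C8–C8a and C6–C7. The step exploits the pattern of ring A, oxygen on C5, C7 and C8a with the chiral C8 chain held between C7 and C8a: in one operation it delivers the arene with the chain in place, O7 as a TIPS ether, O5 as a 4-methoxybenzyl (PMB) ether and only the C8a hydroxyl free, so that ring C can later close through O1 alone. Its precursors are 3-(4-methoxybenzyloxy)cyclobutenone (supplying C8a, C4a, C5, C6) and an (R)-configured triisopropylsilyl ynol ether bearing the TBS-protected 2-hydroxy-3-methylbut-3-enyl chain (supplying C8, C7).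

Key step: step 5

Assumption: (R)-TRIP is taken to give the (R)-carbinol from methacrolein, by analogy with its sense of induction for aryl and other α,β-unsaturated aldehydes; the configuration of 4 is to be checked by Mosher ester analysis and the enantiomeric acid used if the sense proves opposite.

Step 1
Reactants: 1 methacrolein; 2 allenylboronic acid pinacol ester
Product: 4 (R)-2-methylhex-1-en-5-yn-3-ol, via O-pinacolboryl ether 3 (not isolated)
Conditions: 2 (1.3 equiv), (R)-3,3'-bis(2,4,6-triisopropylphenyl)-1,1'-binaphthyl-2,2'-diyl hydrogen phosphate [(R)-TRIP] (5 mol %), 4 Å MS, toluene, 0 °C; aq NaHCO3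
Reagents that add atoms: none
Why: Chiral phosphoric acid catalysed propargylation of an aldehyde with an allenylboronate, which passes through a closed six-membered SE2' transition state in which the acid activates the boronate, so that the catalyst selects the face of the formyl group and sets the only stereocentre, the side-chain carbinol carbon, as (R), while the borate 3 is hydrolysed on work-up.

Step 2
Reactants: 4 (R)-2-methylhex-1-en-5-yn-3-ol
Product: 5 (R)-tert-butyldimethyl[(2-methylhex-1-en-5-yn-3-yl)oxy]silane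
Conditions: TBSCl, imidazole, DMF, 0 °C to rt
Reagents that add atoms: tert-butyldimethylsilyl chloride, CC(C)(C)[Si](C)(C)Cl
Why: Imidazole-promoted silylation of a secondary alcohol (silyl ether formation), which leaves the stereocentre, the alkene and the terminal alkyne untouched and gives a group that should survive base, heat and mild Lewis acid until the last step.

Step 3
Reactants: 5 (R)-tert-butyldimethyl[(2-methylhex-1-en-5-yn-3-yl)oxy]silane
Product: 7 (R)-4-(tert-butyldimethylsilyloxy)-5-methyl-1-(triisopropylsilyloxy)hex-5-en-1-yne, via lithium ynolate 6 (not isolated)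
Conditions: LiN(SiMe3)2 (2.2 equiv), t-BuOOH (1.1 equiv), THF, −78 to 0 °C; then TIPSOTf, −78 to 0 °C; Et3N-deactivated silica
Reagents that add atoms: tert-butyl hydroperoxide, CC(C)(C)OO; triisopropylsilyl trifluoromethanesulfonate, CC(C)[Si](OS(=O)(=O)C(F)(F)F)(C(C)C)C(C)C
Why: The amide base forms the lithium acetylide and lithium tert-butyl peroxide, the acetylide carbon attacks the peroxide oxygen with loss of tert-butoxide to give the ynolate 6 (acetylide oxygenation), and the bulky silyl triflate then reacts at oxygen instead of carbon (O-silylation of an ynolate), the isolated alkene being inert to the nucleophilic peroxide.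

Step 4
Reactants: 8 3-ethoxycyclobut-2-en-1-one; 9 4-methoxybenzyl alcohol
Product: 10 3-(4-methoxybenzyloxy)cyclobut-2-en-1-one
Conditions: 9 (3 equiv), pyridinium p-toluenesulfonate (5 mol %), toluene, 45 °C, reduced pressure (EtOH removed)
Reagents that add atoms: none
Why: Acid-catalysed alkoxy exchange of a vinylogous ester (addition of the alcohol to C3 of the protonated enone and loss of ethanol), driven towards the benzylic ether by excess alcohol and removal of ethanol, with a weak pyridinium acid chosen so that the 4-methoxybenzyl alcohol does not ionise.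

Step 5
Reactants: 10 3-(4-methoxybenzyloxy)cyclobut-2-en-1-one; 7 (R)-4-(tert-butyldimethylsilyloxy)-5-methyl-1-(triisopropylsilyloxy)hex-5-en-1-yne
Product: 15 5-[(4-methoxybenzyl)oxy]-2-[(2R)-2-(tert-butyldimethylsilyloxy)-3-methylbut-3-en-1-yl]-3-(triisopropylsilyloxy)phenol, via vinylketene 11 (not isolated), via vinylcyclobutenone 12 (not isolated), via dienylketene 13 (not isolated), via cyclohexadienone 14 (not isolated)
Conditions: 10 (1.0 equiv), 7 (1.0 equiv), toluene, sealed tube, 110 °C, raised to 135 °C if 10 persists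
Reagents that add atoms: none
Why: On heating, 10 should undergo 4π-electrocyclic cleavage of its C1–C4 bond to the alkoxy vinylketene 11, whose ketene C=C adds [2+2] to the electron-rich triple bond of 7 to give 12, which reopens (4π) to the dienylketene 13. Ring A is then closed by a thermal disrotatory 6π-electrocyclisation of 13 that re-forms the bond between the future C4a and C8a, and the dienone 14 aromatises by enolisation, so the two net new ring bonds are C8–C8a and C6–C7. The closest known reaction type is the Danheiser benzannulation of 3-substituted cyclobutenones with trialkylsilyl ynol ethers, which gives 2,5-disubstituted resorcinol monosilyl ethers; here the 3-substituent is an alkoxy group, which stabilises the four-membered enone and is expected to demand the higher temperature. No stereocentre is created (the sp3 ring carbon of 12 is lost on ring opening), and the existing (R)-carbinol, protected and two bonds away from the nearest reacting carbon, takes no part. The step needs a single regiochemical outcome in the [2+2] event, and the polarisation of the ynol ether secures it: the nucleophilic, chain-bearing alkyne carbon bonds to the electrophilic central carbon of the ketene, so the chain ends up flanked by the new hydroxyl (C8a) and the TIPS ether (C7) with the PMB ether para to it (C5). The ynol ether is far more nucleophilic than the isolated 1,1-disubstituted alkene, which should therefore be left alone, and using no excess of 10 limits acylation of the product phenol by the ketene.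

Step 6
Reactants: 15 5-[(4-methoxybenzyl)oxy]-2-[(2R)-2-(tert-butyldimethylsilyloxy)-3-methylbut-3-en-1-yl]-3-(triisopropylsilyloxy)phenol
Product: 17 2-hydroxy-6-[(4-methoxybenzyl)oxy]-3-[(2R)-2-(tert-butyldimethylsilyloxy)-3-methylbut-3-en-1-yl]-4-(triisopropylsilyloxy)benzaldehyde, via salicyl alcohol 16 (not isolated)
Conditions: MgCl2 (2 equiv), Et3N (4 equiv), (CH2O)n (6 equiv), THF, reflux; pH 5 work-up
Reagents that add atoms: paraformaldehyde (formaldehyde), C=O
Why: Casnati–Skattebøl ortho-formylation, in which the magnesium phenoxide delivers formaldehyde within a chelate to the only unsubstituted ortho carbon (the future C4a, between the free hydroxyl and the PMB ether) to give 16, which a second formaldehyde oxidises by Oppenauer-type hydride transfer, under conditions that silyl and benzyl ethers tolerate.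

Step 7
Reactants: 18 4-hydroxybenzoic acid
Product: 20 4-(triisopropylsilyloxy)benzoic acid, via silyl ester 19 (not isolated)
Conditions: TIPSCl (2.2 equiv), imidazole, DMF, rt; then K2CO3, MeOH/THF/H2O, rt; HCl to pH 3–4
Reagents that add atoms: triisopropylsilyl chloride, CC(C)[Si](Cl)(C(C)C)C(C)C
Why: Both acidic hydroxyls are silylated and the far more labile silyl ester of 19 is then solvolysed selectively by mild carbonate (silyl protection of a phenol), which leaves the aryl triisopropylsilyl ether in place.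

Step 8
Reactants: 20 4-(triisopropylsilyloxy)benzoic acid
Product: 22 2-[dimethyl(oxo)-λ6-sulfanylidene]-1-[4-(triisopropylsilyloxy)phenyl]ethan-1-one, via acid chloride 21 (not isolated)
Conditions: (COCl)2, cat. DMF, CH2Cl2, 0 °C to rt; then Me3S(O)I (3 equiv), KOtBu (3 equiv), THF (methylide preformed at reflux), 0 °C to rt
Reagents that add atoms: trimethylsulfoxonium iodide, C[S+](C)(C)=O.[I-]
Why: Acylation of dimethylsulfoxonium methylide by the acid chloride 21, in which a second equivalent of the methylide deprotonates the acylsulfoxonium salt to the stabilised β-keto sulfoxonium ylide (standard sulfoxonium ylide synthesis), run cold so that the aryl silyl ether is not attacked.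

Step 9
Reactants: 17 2-hydroxy-6-[(4-methoxybenzyl)oxy]-3-[(2R)-2-(tert-butyldimethylsilyloxy)-3-methylbut-3-en-1-yl]-4-(triisopropylsilyloxy)benzaldehyde; 22 2-[dimethyl(oxo)-λ6-sulfanylidene]-1-[4-(triisopropylsilyloxy)phenyl]ethan-1-one
Product: 24 5-[(4-methoxybenzyl)oxy]-8-[(2R)-2-(tert-butyldimethylsilyloxy)-3-methylbut-3-en-1-yl]-7-(triisopropylsilyloxy)-2-[4-(triisopropylsilyloxy)phenyl]-4H-chromen-4-one, via diketone 23 (not isolated)
Conditions: 22 (1.5 equiv), [Cp*RhCl2]2 (4 mol %; Cp* = C5Me5), AgSbF6 (16 mol %), NaOAc (0.3 equiv), PivOH (1 equiv), 1,2-dichloroethane, 80 °C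
Reagents that add atoms: none
Why: Phenol-directed activation of the aldehyde C–H bond by the cationic Cp*Rh catalyst (trivalent rhodium) should give a five-membered acyl rhodacycle that takes up the sulfoxonium ylide as a carbene equivalent with loss of dimethyl sulfoxide, migratory insertion and protodemetalation then give the 1,3-diketone 23, and its acid-assisted cyclodehydration through the only free phenol (on C8a) closes ring C as the flavone (rhodium-catalysed C–H acylmethylation and annulation of a salicylaldehyde with a sulfoxonium ylide).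

Step 10
Reactants: 24 5-[(4-methoxybenzyl)oxy]-8-[(2R)-2-(tert-butyldimethylsilyloxy)-3-methylbut-3-en-1-yl]-7-(triisopropylsilyloxy)-2-[4-(triisopropylsilyloxy)phenyl]-4H-chromen-4-one
Product: 25 5-hydroxy-8-[(2R)-2-(tert-butyldimethylsilyloxy)-3-methylbut-3-en-1-yl]-7-(triisopropylsilyloxy)-2-[4-(triisopropylsilyloxy)phenyl]-4H-chromen-4-one
Conditions: DDQ (1.5 equiv), CH2Cl2/pH 7 phosphate buffer, 0 °C to rt
Reagents that add atoms: none
Why: Oxidative cleavage of a 4-methoxybenzyl ether with DDQ (hydride abstraction from the electron-rich benzylic position and hydrolysis of the resulting oxocarbenium ion), which in a buffered two-phase medium should leave the silyl ethers, the alkene and the allylic silyl ether untouched and frees the C5 hydroxyl before any other phenol is exposed to the oxidant.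

Step 11
Reactants: 25 5-hydroxy-8-[(2R)-2-(tert-butyldimethylsilyloxy)-3-methylbut-3-en-1-yl]-7-(triisopropylsilyloxy)-2-[4-(triisopropylsilyloxy)phenyl]-4H-chromen-4-one
Product: 26 5,7-dihydroxy-8-[(2R)-2-hydroxy-3-methylbut-3-en-1-yl]-2-(4-hydroxyphenyl)-4H-chromen-4-one (CNP0315675.1)
Conditions: Bu4NF (6 equiv), AcOH (6 equiv), THF, 0 °C to rt
Reagents that add atoms: none
Why: Fluoride-driven cleavage of the three silyl ethers (formation of strong Si–F bonds), buffered with acetic acid so that neither strong acid nor strong base meets the allylic alcohol, the isopropenyl group or the C7 hydroxyl beside it, which should give the target with the (R)-carbinol unchanged.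

Compound list
1 | methacrolein | C=C(C)C=O | starting material
2 | allenylboronic acid pinacol ester (4,4,5,5-tetramethyl-2-(propa-1,2-dien-1-yl)-1,3,2-dioxaborolane) | C=C=CB1OC(C)(C)C(C)(C)O1 | starting material
3 | (R)-4,4,5,5-tetramethyl-2-[(2-methylhex-1-en-5-yn-3-yl)oxy]-1,3,2-dioxaborolane | C=C(C)[C@H](OB1OC(C)(C)C(C)(C)O1)CC#C | intermediate
4 | (R)-2-methylhex-1-en-5-yn-3-ol | C=C(C)[C@H](O)CC#C | intermediate
5 | (R)-tert-butyldimethyl[(2-methylhex-1-en-5-yn-3-yl)oxy]silane | C=C(C)[C@H](O[Si](C)(C)C(C)(C)C)CC#C | intermediate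
6 | lithium (R)-4-(tert-butyldimethylsilyloxy)-5-methylhex-5-en-1-yn-1-olate | C=C(C)[C@H](O[Si](C)(C)C(C)(C)C)CC#C[O-].[Li+] | intermediate
7 | (R)-4-(tert-butyldimethylsilyloxy)-5-methyl-1-(triisopropylsilyloxy)hex-5-en-1-yne | C=C(C)[C@H](O[Si](C)(C)C(C)(C)C)CC#CO[Si](C(C)C)(C(C)C)C(C)C | intermediate
8 | 3-ethoxycyclobut-2-en-1-one | CCOC1=CC(=O)C1 | starting material
9 | 4-methoxybenzyl alcohol | COc1ccc(CO)cc1 | starting material
10 | 3-(4-methoxybenzyloxy)cyclobut-2-en-1-one | COc1ccc(COC2=CC(=O)C2)cc1 | intermediate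
11 | 3-(4-methoxybenzyloxy)buta-1,3-dien-1-one (vinylketene) | C=C(OCc1ccc(OC)cc1)C=C=O | intermediate
12 | 2-[(2R)-2-(tert-butyldimethylsilyloxy)-3-methylbut-3-en-1-yl]-4-[1-(4-methoxybenzyloxy)vinyl]-3-(triisopropylsilyloxy)cyclobut-2-en-1-one (either epimer at C4) | C=C(C)[C@H](O[Si](C)(C)C(C)(C)C)CC1=C(O[Si](C(C)C)(C(C)C)C(C)C)C(C(=C)OCc2ccc(OC)cc2)C1=O | intermediate
13 | 2-[(2R)-2-(tert-butyldimethylsilyloxy)-3-methylbut-3-en-1-yl]-5-(4-methoxybenzyloxy)-3-(triisopropylsilyloxy)hexa-1,3,5-trien-1-one (ketene carbon and alkoxyvinyl group cis across C3=C4) | C=C(C)[C@H](O[Si](C)(C)C(C)(C)C)CC(=C=O)/C(O[Si](C(C)C)(C(C)C)C(C)C)=C\C(=C)OCc1ccc(OC)cc1 | intermediate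
14 | 2-[(2R)-2-(tert-butyldimethylsilyloxy)-3-methylbut-3-en-1-yl]-5-(4-methoxybenzyloxy)-3-(triisopropylsilyloxy)cyclohexa-2,4-dien-1-one | C=C(C)[C@H](O[Si](C)(C)C(C)(C)C)CC1=C(O[Si](C(C)C)(C(C)C)C(C)C)C=C(OCc2ccc(OC)cc2)CC1=O | intermediate
15 | 5-[(4-methoxybenzyl)oxy]-2-[(2R)-2-(tert-butyldimethylsilyloxy)-3-methylbut-3-en-1-yl]-3-(triisopropylsilyloxy)phenol | C=C(C)[C@H](O[Si](C)(C)C(C)(C)C)Cc1c(O)cc(OCc2ccc(OC)cc2)cc1O[Si](C(C)C)(C(C)C)C(C)C | intermediate
16 | 2-(hydroxymethyl)-3-[(4-methoxybenzyl)oxy]-6-[(2R)-2-(tert-butyldimethylsilyloxy)-3-methylbut-3-en-1-yl]-5-(triisopropylsilyloxy)phenol | C=C(C)[C@H](O[Si](C)(C)C(C)(C)C)Cc1c(O)c(CO)c(OCc2ccc(OC)cc2)cc1O[Si](C(C)C)(C(C)C)C(C)C | intermediate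
17 | 2-hydroxy-6-[(4-methoxybenzyl)oxy]-3-[(2R)-2-(tert-butyldimethylsilyloxy)-3-methylbut-3-en-1-yl]-4-(triisopropylsilyloxy)benzaldehyde | C=C(C)[C@H](O[Si](C)(C)C(C)(C)C)Cc1c(O)c(C=O)c(OCc2ccc(OC)cc2)cc1O[Si](C(C)C)(C(C)C)C(C)C | intermediate
18 | 4-hydroxybenzoic acid | O=C(O)c1ccc(O)cc1 | starting material
19 | triisopropylsilyl 4-(triisopropylsilyloxy)benzoate | CC(C)[Si](OC(=O)c1ccc(O[Si](C(C)C)(C(C)C)C(C)C)cc1)(C(C)C)C(C)C | intermediate
20 | 4-(triisopropylsilyloxy)benzoic acid | CC(C)[Si](Oc1ccc(C(=O)O)cc1)(C(C)C)C(C)C | intermediate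
21 | 4-(triisopropylsilyloxy)benzoyl chloride | CC(C)[Si](Oc1ccc(C(=O)Cl)cc1)(C(C)C)C(C)C | intermediate
22 | 2-[dimethyl(oxo)-λ6-sulfanylidene]-1-[4-(triisopropylsilyloxy)phenyl]ethan-1-one | CS(C)(=O)=CC(=O)c1ccc(O[Si](C(C)C)(C(C)C)C(C)C)cc1 | intermediate
23 | 1-{2-hydroxy-6-[(4-methoxybenzyl)oxy]-3-[(2R)-2-(tert-butyldimethylsilyloxy)-3-methylbut-3-en-1-yl]-4-(triisopropylsilyloxy)phenyl}-3-[4-(triisopropylsilyloxy)phenyl]propane-1,3-dione | C=C(C)[C@H](O[Si](C)(C)C(C)(C)C)Cc1c(O)c(C(=O)CC(=O)c3ccc(O[Si](C(C)C)(C(C)C)C(C)C)cc3)c(OCc2ccc(OC)cc2)cc1O[Si](C(C)C)(C(C)C)C(C)C | intermediate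
24 | 5-[(4-methoxybenzyl)oxy]-8-[(2R)-2-(tert-butyldimethylsilyloxy)-3-methylbut-3-en-1-yl]-7-(triisopropylsilyloxy)-2-[4-(triisopropylsilyloxy)phenyl]-4H-chromen-4-one | C=C(C)[C@H](O[Si](C)(C)C(C)(C)C)Cc1c(O[Si](C(C)C)(C(C)C)C(C)C)cc(OCc4ccc(OC)cc4)c2c(=O)cc(-c3ccc(O[Si](C(C)C)(C(C)C)C(C)C)cc3)oc12 | intermediate
25 | 5-hydroxy-8-[(2R)-2-(tert-butyldimethylsilyloxy)-3-methylbut-3-en-1-yl]-7-(triisopropylsilyloxy)-2-[4-(triisopropylsilyloxy)phenyl]-4H-chromen-4-one | C=C(C)[C@H](O[Si](C)(C)C(C)(C)C)Cc1c(O[Si](C(C)C)(C(C)C)C(C)C)cc(O)c2c(=O)cc(-c3ccc(O[Si](C(C)C)(C(C)C)C(C)C)cc3)oc12 | intermediate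
26 | 5,7-dihydroxy-8-[(2R)-2-hydroxy-3-methylbut-3-en-1-yl]-2-(4-hydroxyphenyl)-4H-chromen-4-one (CNP0315675.1) | C=C(C)[C@H](O)Cc1c(O)cc(O)c2c(=O)cc(-c3ccc(O)cc3)oc12 | target

Total step count: 11. Longest linear sequence: 8 steps (1, 2, 3, 5, 6, 9, 10, 11) from methacrolein.

Steps most likely to fail

Step 5. The electrocyclic opening of the donor-stabilised cyclobutenone may be slower than thermal isomerisation of the siloxyalkyne to a silylketene (silyl shift from oxygen to carbon), so that the alkyne is lost before the ketene is formed. The fallback releases the same vinylketene without any ring opening. It sets out from 4-methoxybenzyl alcohol 9 and siloxyalkyne 7 and comes back to the route at phenol 15. Alcohol 9 is added in Michael fashion to ethyl but-2-ynoate (cat. NaH, THF) to give ethyl (E)-3-(4-methoxybenzyloxy)but-2-enoate F1. Saponification (LiOH, THF/H2O) gives (E)-3-(4-methoxybenzyloxy)but-2-enoic acid F2. 1-Chloro-N,N,2-trimethylprop-1-en-1-amine converts F2 under neutral conditions into (E)-3-(4-methoxybenzyloxy)but-2-enoyl chloride F3. This is added slowly to 7 and Et3N in toluene at room temperature. Deprotonation at the γ-methyl group with loss of chloride (1,4-dehydrochlorination) generates vinylketene 11, which is trapped by 7 as 12, and warming to about 80 °C should complete the sequence to 15.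

Step 9. Metalation of the formyl C–H bond, which is flanked by two oxygen substituents, may be slow, leaving the ylide to decompose; or the Lewis-acidic metal salts at 80 °C may remove the PMB or silyl groups before ring C has closed. The fallback sets out from aldehyde 17 and comes back at flavone 24. 4-Ethynylphenol is silylated (TIPSCl, imidazole) to triisopropyl(4-ethynylphenoxy)silane F4. Its lithium acetylide (n-BuLi, THF, −78 °C, 2.3 equiv, the first equivalent taken up by the phenol) is added to 17 to give the propargylic alcohol 2-{1-hydroxy-3-[4-(triisopropylsilyloxy)phenyl]prop-2-yn-1-yl}-3-[(4-methoxybenzyl)oxy]-6-[(2R)-2-(tert-butyldimethylsilyloxy)-3-methylbut-3-en-1-yl]-5-(triisopropylsilyloxy)phenol F5, as a mixture of epimers at the new carbinol that converge in the next operation. MnO2 in CH2Cl2 oxidises it to the ynone 1-{2-hydroxy-6-[(4-methoxybenzyl)oxy]-3-[(2R)-2-(tert-butyldimethylsilyloxy)-3-methylbut-3-en-1-yl]-4-(triisopropylsilyloxy)phenyl}-3-[4-(triisopropylsilyloxy)phenyl]prop-2-yn-1-one F6. Et2NH in EtOH then effects conjugate addition and six-membered ring closure through the C8a phenol with loss of the amine, which should give 24.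

Step 1. Facial selectivity may be poor in the addition to a small, α-branched enal, and the resulting enantiomeric impurity could not be removed later. The fallback uses a covalently bound auxiliary whose diastereomers can be separated. It sets out from methacrolein 1 and comes back at siloxyalkyne 7 through ynolate 6. (R)-2-Hydroxy-1,2,2-triphenylethyl acetate [(R)-HYTRA], doubly deprotonated with LiN(iPr)2 in THF at −78 °C, is added to 1 to give (1R)-2-hydroxy-1,2,2-triphenylethyl (3R)-3-hydroxy-4-methylpent-4-enoate F7. The (R)-carbinol is the sense this auxiliary is expected to give, as with simple aldehydes, and the minor diastereomer is removed by crystallisation. K2CO3 in MeOH transesterifies F7 to methyl (R)-3-hydroxy-4-methylpent-4-enoate F8 and returns the triphenylglycol. TBSCl and imidazole give methyl (R)-3-(tert-butyldimethylsilyloxy)-4-methylpent-4-enoate F9. Under Kowalski ester homologation conditions (CH2Br2 and lithium 2,2,6,6-tetramethylpiperidide, THF, −78 °C; then n-BuLi, −78 °C to rt) the ester should rearrange to ynolate 6; the intermediate enolate forms on the dibrominated side, so the β-silyloxy group is not eliminated. Trapping with TIPSOTf at −78 °C gives 7.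

Further compounds
F1 | step 5 | ethyl (E)-3-(4-methoxybenzyloxy)but-2-enoate | CCOC(=O)/C=C(\C)OCc1ccc(OC)cc1
F2 | step 5 | (E)-3-(4-methoxybenzyloxy)but-2-enoic acid | OC(=O)/C=C(\C)OCc1ccc(OC)cc1
F3 | step 5 | (E)-3-(4-methoxybenzyloxy)but-2-enoyl chloride | ClC(=O)/C=C(\C)OCc1ccc(OC)cc1
F4 | step 9 | triisopropyl(4-ethynylphenoxy)silane | C#Cc1ccc(O[Si](C(C)C)(C(C)C)C(C)C)cc1
F5 | step 9 | 2-{1-hydroxy-3-[4-(triisopropylsilyloxy)phenyl]prop-2-yn-1-yl}-3-[(4-methoxybenzyl)oxy]-6-[(2R)-2-(tert-butyldimethylsilyloxy)-3-methylbut-3-en-1-yl]-5-(triisopropylsilyloxy)phenol | C=C(C)[C@H](O[Si](C)(C)C(C)(C)C)Cc1c(O)c(C(O)C#Cc3ccc(O[Si](C(C)C)(C(C)C)C(C)C)cc3)c(OCc2ccc(OC)cc2)cc1O[Si](C(C)C)(C(C)C)C(C)C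
F6 | step 9 | 1-{2-hydroxy-6-[(4-methoxybenzyl)oxy]-3-[(2R)-2-(tert-butyldimethylsilyloxy)-3-methylbut-3-en-1-yl]-4-(triisopropylsilyloxy)phenyl}-3-[4-(triisopropylsilyloxy)phenyl]prop-2-yn-1-one | C=C(C)[C@H](O[Si](C)(C)C(C)(C)C)Cc1c(O)c(C(=O)C#Cc3ccc(O[Si](C(C)C)(C(C)C)C(C)C)cc3)c(OCc2ccc(OC)cc2)cc1O[Si](C(C)C)(C(C)C)C(C)C
F7 | step 1 | (1R)-2-hydroxy-1,2,2-triphenylethyl (3R)-3-hydroxy-4-methylpent-4-enoate | C=C(C)[C@H](O)CC(=O)O[C@H](c1ccccc1)C(O)(c1ccccc1)c1ccccc1
F8 | step 1 | methyl (R)-3-hydroxy-4-methylpent-4-enoate | C=C(C)[C@H](O)CC(=O)OC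
F9 | step 1 | methyl (R)-3-(tert-butyldimethylsilyloxy)-4-methylpent-4-enoate | C=C(C)[C@H](O[Si](C)(C)C(C)(C)C)CC(=O)OC
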